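Take a small charge of Q, 1.0 M against 1.80 M of E, and follow J for 2.0 h at 0 °C.

| flask | Q | E | temperature | remark | time |
|---|---|---|---|---|---|
| north | 1 M | 1.8 M | 0 °C | the very flask that is asked about, followed so far |  |
| south-west | 2 M | 1.8 M | 6 °C | run made earlier |  |
| flask | 1.0 M | 1.80 M | 0 °C |  | 2.0 h |

| north: time / min | north: J / % | south-west: time / min | south-west: J / % |
|---|---|---|---|
| 6.00 | 11.1 | 1.00 | 1.8 |
| 20.0 | 23.1 | 1.50 | 3.5 |
| 30.0 | 30.2 | 2.50 | 7.3 |
| 50.0 | 35.6 | 4.00 | 9.3 |
| 80.0 | 38.6 | 8.00 | 14.9 |
| 90.0 | 41.4 | 12.0 | 17.1 |

(scatter of a reading: 1 percentage point)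

* J, in percent of the Q first charged, at 2.0 h
* the remedy with the largest gain of J, or "none" below 2 percentage points (autumn / summer / spring / none)
* J present, with what was taken out counted in, in percent of the Q first charged, after autumn
* J present, with what was taken out counted in, in percent of the Q first charged, after spring

- autumn: change nothing and wait 2.0 h more
- summer: at 2.0 h raise the temperature by 25 K, then wait 2.0 h
- spring: at 2.0 h take out 90 % of the J then present, then wait 2.0 h

- what is taken out of J is counted as made

Use the bench rule for a curve that levels off: treat the late readings as the large part and reckon only what more waiting adds. Take the equally spaced north readings at 20.0 min, 50.0 min and 80.0 min, whose second gain is 0.240 of the first. Apply that ratio once more, and the next step adds 0.72 percentage points. Put this on the mean of the last two readings, 40.0 %, and my estimate for J at 2.0 h is 40.7 %.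

The correction is smaller than the scatter of one reading, 1 point, so here the rule stops working: a further gain of that size stands inside the scatter.

Now compare the levels as concentrations. The last north reading is 0.414 M of J, and the last south-west reading is 0.342 M, still rising by 2.2 points in its final step. Twice the Q, at 6 °C against 0 °C, has not doubled [J] in these readings, so I divide [J] by the [E] charged. Call this the E yield, J at the levelling per E charged 0.226. Its border is plain: the E charges of the two runs stand in the ratio 1.00, so these runs cannot test any change of E.

The forecast gives 41 % (38.5 % to 44 %), 43 % after autumn and 58 % after spring, and picks spring. It reads the level as “set by the absolute J concentration”, whereas my reckoning ties that level to the E charged.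

The flask gives 41.3 % at 2.0 h.

    E + Z → J (k = 0.0483 L mol⁻¹ min⁻¹, Ea = 66.0 kJ mol⁻¹)
    Q + E → L (k = 0.0213 L mol⁻¹ min⁻¹, Ea = 52.0 kJ mol⁻¹)
    Q + E ⇌ Z (K = 0.430 L mol⁻¹, k = 0.550 L mol⁻¹ min⁻¹, Ea = 51.0 kJ mol⁻¹, ΔH = 26.0 kJ mol⁻¹)
    L ⇌ D (K = 0.337, k = 0.0473 min⁻¹, Ea = 75.0 kJ mol⁻¹, ΔH = −34.0 kJ mol⁻¹)
    Q + L → G (k = 0.00399 L mol⁻¹ min⁻¹, Ea = 60.0 kJ mol⁻¹)
    (constants at 0 °C)

Summer brings the largest gain, 5 points, while autumn and spring each bring 1.9 points, under the 2 points margin, and both end at 43.1 %. At 120 min the flask holds 7.25 % of its Q free. Now take the neighbour charged with 1.1 M of E, everything else as in the flask. The E yield puts J there at 24.9 %, and that neighbour gives 21.4 % at 2.0 h.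

The readings are simulated from invented constants; the scatter is artificial.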